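## Analysis of the target

Compound 27 is made of two flavonol units joined only by one oxygen that bridges C4' of both B rings. Half 1 is a 3,5-dihydroxy-7-methoxyflavone whose ring B keeps a free 3'-OH; half 2 is a 3,5,7-trihydroxyflavone whose ring B carries a 3'-OMe. There is no stereocentre and no axis to control, so the problem is one of regiochemistry and of telling seven oxygen substituents apart. Two of them must end as methyl ethers (C7 of half 1, C3' of half 2) and five as free hydroxyls. The free 3-hydroxy-4-keto and 5-hydroxy-4-keto arrays chelate metals, oxidise in basic air and make the compound poorly soluble, so they are best set free in the last step. The diaryl ether has an oxygen substituent ortho to it on each ring, and because the halves differ, the two flavonols must be built one after the other on a preformed diaryl ether. The strategy rests on ring A of half 2: C5–O, C7–O and C8a–O1 are mutually meta, which is the 1,3,5 pattern of 12 with bromine in the place of O1. Ring A can therefore enter as a 2-bromobenzoyl electrophile, and O1–C8a is made last by attack of a diketone enolate oxygen.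

## Retrosynthetic reasoning

**27 from 26.** The last operation cuts only five O–CH2Ph bonds by hydrogenolysis. Every oxygen that must end as OH travels as a benzyl ether (the 3-OH of half 1 is already free in 26), and every oxygen that must end as OMe is methylated from the start. The sensitive polyphenol then exists only at the end.

**26 from 24 through 25.** Half 1 is cut at O1–C2 and at C3–O, which is an Algar–Flynn–Oyamada oxidation of the 2'-hydroxychalcone 24 via the dihydroflavonol 25. This turns an aldehyde into a flavonol in two operations and needs no metal or strong acid in the presence of half 2. The forward reaction must send the phenoxide to the β-carbon (six-membered ring) and not to the α-carbon.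

**24 from 20 and 23.** The enone double bond is cut by a Claisen–Schmidt condensation. The 5-OH/7-OMe difference of half 1 is thereby moved into a small building block: 23 comes from 21 by methylation of the one non-chelated hydroxyl (22) and benzylation of one of the two equivalent chelated hydroxyls.

**20 from 19.** The aldehyde is carried as an ethylene acetal, because it has to pass an organolithium step and an enolate step before it is needed.

**19 from 18 (key disconnection).** Ring C of half 2 is cut at O1–C8a and not at the usual O1–C2. The usual cut needs a free ortho phenol on a phloroglucinol-type ring A, one of three equivalent hydroxyls to be singled out, and an acidic cyclodehydration. The O1–C8a cut lets both ring A oxygens be benzylated identically from the outset, lets the bromine mark the site of closure, and leaves no phenol free at any stage. The 3-oxygen is already in the chain as a benzyl ether, so 19 is at the flavonol oxidation level. The forward reaction is a copper-catalysed intramolecular O-arylation of the enolate of 18.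

**18 from 17, and 17 from 11 and 15.** The C3–C4 bond of half 2 is cut: an aldol addition of the α-benzyloxy ketone 11 to the bromoaldehyde 15 gives 17, and a Dess–Martin oxidation gives the diketone 18. An aldol route is chosen over direct C-acylation because it has no O- versus C-acylation question.

**15 from 13 and 12.** The formyl carbon is removed (Vilsmeier formylation of 13), then the two benzyl groups, which leads back to 12. The formylation must go ortho to bromine and not between the two benzyloxy groups.

**11 from 5 and 8, and 8 from 6 and 7.** The aryl–carbonyl bond (C1'–C2 of half 2) is cut. The bromide of 5 is a latent aryl anion, and the Weinreb amide 8 brings C2 and C3 with the 3-oxygen already benzylated. This avoids α-oxidation of a methyl ketone next to an acid-labile acetal.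

**5 from 4, 4 from 2 and 3, and 2 from 1.** The diaryl ether C–O bond is cut on the aldehyde ring, where the para formyl group activates fluoride for SNAr. The phenol 3 carries its bromide through untouched, so the handle for the next C–C bond is already in place.

## Alternatives that were turned down

**Alternative 1:** The bonds C3'–C4' and C5'–C6' of ring B of half 2 are cut. In the forward sense the pyranone A2 and the aryl ethynyl ether A3 would combine in a Diels–Alder reaction followed by decarboxylative cycloreversion to give the benzoate A1, with the diaryl ether already in place.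
- For it: the diaryl ether needs no SNAr or Ullmann step, and the regiochemistry follows from polarisation, since the nucleophilic terminal carbon of A3 bonds to C6 of A2. On this point it is stronger than the chosen route, because it does not depend on activation of an aryl fluoride.
- Against it: it spends its key step on the bond set that step 2 forms in one operation from simple arenes. A2 and A3 each need their own multistep preparation, and A3 is a labile ynol ether. After A1 all of ring C and ring A of half 2, and all of half 1, are still to be made.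
- Comparison: the chosen strategy gives a one-step diaryl ether that already carries the bromide handle, and places its key step on the chromone ring.

**Alternative 2:** The C4a–C5 bond of half 2 is cut, so that ring A comes from an open chain. The triketo ester A4 would cyclise with A5 by Claisen attack of chain carbon C6 on the ester carbon to give the 2',4',6'-trihydroxychalcone A6.
- For it: it is biomimetic, needs no halogen, no transition metal and no protecting group on ring A, and all three ring A oxygens come from chain carbonyls. On atom economy of ring A it is stronger.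
- Against it: A4 is a polycarbonyl enone that is hard to make and to keep. An aldol mode of ring closure, lactonisation to a pyranone and conjugate addition to the enone all compete with the Claisen mode. A6 is only at the chalcone oxidation level and has a free phloroglucinol ring, so it would isomerise by conjugate addition of an ortho hydroxyl. Reaching the flavonol would need reprotection and an oxidative cyclisation on a 6'-oxygenated chalcone, the weakest case of that reaction.
- Comparison: the chosen key step closes ring C directly at the flavonol oxidation level, with the C3 oxygen in place and ring A protected for the final hydrogenolysis.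

**Alternative 3:** The bonds C4a–C5 and C8–C8a of half 1 are cut. The bromopyranone A7 and the Brassard-type diene A8 would undergo a Diels–Alder reaction and aromatise by two eliminations to give A9, with ring A of half 1 closed.
- For it: the diene delivers the 7-OMe and a free 5-OH in one step. Here it is stronger than the chosen route, which relies on a selective methylation to reach 22.
- Against it: A7, a fully substituted 4-pyranone carrying the diaryl ether, needs a long preparation. Its C5=C6 bond is part of a vinylogous ester and is a reluctant dienophile, so forcing conditions would compete with desilylation of A8. The benzoate of A9 must still be turned into the whole of half 2.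
- Comparison: the chosen route takes the 7-OMe from a cheap acetophenone and uses a ring closure that is established on 1-(2-haloaryl)-1,3-diketones.

Key step: step 10

Remark on the chemistry: 27 is achiral. Compounds 10, 17, 18 and 25 are racemic (17 a mixture of diastereomers), and all their stereocentres are removed before 27, so none needs control. The SMILES of 25 shows one enantiomer of the trans racemate.

## Route

Step 1
Reactants: 1 4-fluoro-3-hydroxybenzaldehyde
Product: 2 3-(benzyloxy)-4-fluorobenzaldehyde
Conditions: BnBr, K2CO3, DMF, rt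
Reagents that add atoms: benzyl bromide, BrCc1ccccc1
Why: Williamson ether synthesis on an acidic phenol; the benzyl ether masks the future 3'-OH of half 1 until the final hydrogenolysis.

Step 2
Reactants: 2 3-(benzyloxy)-4-fluorobenzaldehyde; 3 4-bromo-2-methoxyphenol
Product: 4 3-(benzyloxy)-4-(4-bromo-2-methoxyphenoxy)benzaldehyde
Conditions: K2CO3, DMSO, 110 °C
Reagents that add atoms: none
Why: SNAr; the phenoxide of 3 adds at the fluorine-bearing carbon of 2, the para formyl group stabilises the Meisenheimer intermediate and fluoride leaves. The unactivated aryl bromide of 3 should not take part.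

Step 3
Reactants: 4 3-(benzyloxy)-4-(4-bromo-2-methoxyphenoxy)benzaldehyde
Product: 5 2-[3-(benzyloxy)-4-(4-bromo-2-methoxyphenoxy)phenyl]-1,3-dioxolane
Conditions: ethylene glycol, pTsOH (cat.), toluene, reflux, Dean–Stark
Reagents that add atoms: ethane-1,2-diol, OCCO
Why: Acid-catalysed acetalisation driven by removal of water; the dioxolane protects the aldehyde from the organolithium and enolate chemistry that follows.

Step 4
Reactants: 6 (benzyloxy)acetyl chloride; 7 N,O-dimethylhydroxylamine hydrochloride
Product: 8 2-(benzyloxy)-N-methoxy-N-methylacetamide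
Conditions: Et3N, CH2Cl2, 0 °C to rt
Reagents that add atoms: none
Why: Acylation of the amine by the acid chloride gives the Weinreb amide, a two-carbon acyl donor that already carries the benzylated 3-oxygen of half 2.

Step 5
Reactants: 5 2-[3-(benzyloxy)-4-(4-bromo-2-methoxyphenoxy)phenyl]-1,3-dioxolane; 8 2-(benzyloxy)-N-methoxy-N-methylacetamide
Product: 11 2-(benzyloxy)-1-{4-[2-(benzyloxy)-4-(1,3-dioxolan-2-yl)phenoxy]-3-methoxyphenyl}ethan-1-one, via aryllithium 9 (not isolated), via tetrahedral lithium adduct 10 (not isolated)
Conditions: n-BuLi, THF, −78 °C; then 8, −78 to −20 °C; aq NH4Cl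
Reagents that add atoms: none
Why: Bromine–lithium exchange is faster than any ortho-metalation at −78 °C, and the Weinreb ketone synthesis stops at the chelated adduct 10, which gives the ketone only on work-up. Ethers and the dioxolane are inert to the aryllithium.

Step 6
Reactants: 12 5-bromoresorcinol
Product: 13 1,3-bis(benzyloxy)-5-bromobenzene
Conditions: BnBr, K2CO3, DMF, 60 °C
Reagents that add atoms: benzyl bromide, BrCc1ccccc1
Why: Double Williamson etherification; both ring A oxygens of half 2 receive the same protecting group, which is possible because ring A will react as the electrophile.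

Step 7
Reactants: 13 1,3-bis(benzyloxy)-5-bromobenzene
Product: 15 2,4-bis(benzyloxy)-6-bromobenzaldehyde, via iminium salt 14 (not isolated)
Conditions: POCl3, DMF, 0 to 70 °C; then aq NaOAc
Reagents that add atoms: N,N-dimethylformamide, CN(C)C=O; water, O
Why: Vilsmeier–Haack formylation; the chloroiminium reagent should attack the position para to one benzyloxy group and ortho to the other (next to bromine), since the position between the two benzyloxy groups is shielded on both sides. Buffered hydrolysis of 14 gives the aldehyde.

Step 8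
Reactants: 11 2-(benzyloxy)-1-{4-[2-(benzyloxy)-4-(1,3-dioxolan-2-yl)phenoxy]-3-methoxyphenyl}ethan-1-one; 15 2,4-bis(benzyloxy)-6-bromobenzaldehyde
Product: 17 2-(benzyloxy)-3-[2,4-bis(benzyloxy)-6-bromophenyl]-1-{4-[2-(benzyloxy)-4-(1,3-dioxolan-2-yl)phenoxy]-3-methoxyphenyl}-3-hydroxypropan-1-one (mixture of racemic diastereomers), via lithium enolate 16 (not isolated)
Conditions: LiHMDS, THF, −78 °C; then 15, −78 °C; aq NH4Cl at −78 °C
Reagents that add atoms: none
Why: Directed aldol addition of a preformed, chelated lithium enolate to a non-enolisable aldehyde forms the future C3–C4 bond of half 2. The diastereomer ratio is immaterial because both stereocentres are removed in steps 9 and 10.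

Step 9
Reactants: 17 the aldol adduct from step 8
Product: 18 2-(benzyloxy)-1-[2,4-bis(benzyloxy)-6-bromophenyl]-3-{4-[2-(benzyloxy)-4-(1,3-dioxolan-2-yl)phenoxy]-3-methoxyphenyl}propane-1,3-dione (racemic, partly enolised)
Conditions: DMP (1.2 equiv), NaHCO3, CH2Cl2, 0 °C to rt
Reagents that add atoms: none
Why: Dess–Martin oxidation of a β-hydroxy ketone to the 1,3-diketone under buffered, near-neutral conditions that spare the acetal and benzyl ethers. A small excess and short contact time should limit oxidation at C2.

Step 10
Reactants: 18 2-(benzyloxy)-1-[2,4-bis(benzyloxy)-6-bromophenyl]-3-{4-[2-(benzyloxy)-4-(1,3-dioxolan-2-yl)phenoxy]-3-methoxyphenyl}propane-1,3-dione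
Product: 19 3,5,7-tris(benzyloxy)-2-{4-[2-(benzyloxy)-4-(1,3-dioxolan-2-yl)phenoxy]-3-methoxyphenyl}-4H-chromen-4-one
Conditions: CuI (10 mol %), 1,10-phenanthroline (20 mol %), Cs2CO3, DMF, 90 °C, dilute, under N2
Reagents that add atoms: none
Why: This is an intramolecular Ullmann-type C–O coupling, the established copper-catalysed enolate O-arylation that converts 1-(2-haloaryl)-1,3-diketones into flavones. Cs2CO3 removes the doubly activated C2 proton of 18, the enolate binds phenanthroline-ligated monovalent copper through the oxygen on the ring B side, the aryl bromide adds oxidatively to give a trivalent copper aryl alkoxide, and reductive elimination forms O1–C8a and returns monovalent copper. Ring C closes in a 6-exo-trig sense at the aromatic carbon, the breaking C–Br bond being exocyclic to the new pyranone ring. The ortho ketone holds the bromide within reach and eases oxidative addition, and both benzyloxy groups of ring A are meta to the bromide, so they do not push electron density onto the reacting carbon. No stereocentre is formed, and the one at C2 of 18 is lost on enolisation. The step needs O- over C-arylation and a choice between the two enolate oxygens; ring size decides both, because only the ring B-side oxygen reaches the C–Br carbon through a six-membered array, while C2 or the other oxygen would have to close a four-membered ring. The 3-oxygen passes through as its benzyl ether, so 19 is already at the flavonol oxidation level. Dilute, anhydrous conditions should hold back intermolecular coupling and retro-Claisen cleavage.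

Step 11
Reactants: 19 3,5,7-tris(benzyloxy)-2-{4-[2-(benzyloxy)-4-(1,3-dioxolan-2-yl)phenoxy]-3-methoxyphenyl}-4H-chromen-4-one
Product: 20 3-(benzyloxy)-4-{2-methoxy-4-[3,5,7-tris(benzyloxy)-4-oxo-4H-chromen-2-yl]phenoxy}benzaldehyde
Conditions: 1 M aq HCl, THF, rt
Reagents that add atoms: water, O
Why: Acid-catalysed acetal hydrolysis; benzyl ethers, the diaryl ether and the chromone are stable to dilute acid at room temperature.

Step 12
Reactants: 21 1-(2,4,6-trihydroxyphenyl)ethan-1-one
Product: 22 1-(2,6-dihydroxy-4-methoxyphenyl)ethan-1-one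
Conditions: Me2SO4 (1.0 equiv), K2CO3 (1.0 equiv), acetone, reflux
Reagents that add atoms: dimethyl sulfate, COS(=O)(=O)OC
Why: Selective O-methylation; the 4-hydroxyl is the most acidic and the only one not hydrogen-bonded to the ketone, so one equivalent of base and electrophile should alkylate it first.

Step 13
Reactants: 22 1-(2,6-dihydroxy-4-methoxyphenyl)ethan-1-one
Product: 23 1-[2-(benzyloxy)-6-hydroxy-4-methoxyphenyl]ethan-1-one
Conditions: BnBr (1.0 equiv), K2CO3, acetone, reflux
Reagents that add atoms: benzyl bromide, BrCc1ccccc1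
Why: Williamson mono-benzylation of one of two equivalent hydroxyls; after the first alkylation the remaining hydroxyl is strongly chelated to the ketone and hindered, which should stop the reaction at the mono-ether.

Step 14
Reactants: 20 3-(benzyloxy)-4-{2-methoxy-4-[3,5,7-tris(benzyloxy)-4-oxo-4H-chromen-2-yl]phenoxy}benzaldehyde; 23 1-[2-(benzyloxy)-6-hydroxy-4-methoxyphenyl]ethan-1-one
Product: 24 (E)-1-[2-(benzyloxy)-6-hydroxy-4-methoxyphenyl]-3-[3-(benzyloxy)-4-{2-methoxy-4-[3,5,7-tris(benzyloxy)-4-oxo-4H-chromen-2-yl]phenoxy}phenyl]prop-2-en-1-one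
Conditions: KOH, EtOH/THF, rt
Reagents that add atoms: none
Why: Claisen–Schmidt condensation; the acetophenone enolate adds to the non-enolisable aldehyde and E1cB loss of water gives the conjugated E-enone. The fully alkylated, electron-rich chromone of half 2 should tolerate cold alkali.

Step 15
Reactants: 24 the chalcone from step 14
Product: 26 5-(benzyloxy)-2-[3-(benzyloxy)-4-{2-methoxy-4-[3,5,7-tris(benzyloxy)-4-oxo-4H-chromen-2-yl]phenoxy}phenyl]-3-hydroxy-7-methoxy-4H-chromen-4-one, via dihydroflavonol 25 (not isolated)
Conditions: 30% aq H2O2, NaOH, MeOH/THF, 0 °C to rt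
Reagents that add atoms: hydrogen peroxide, OO
Why: Algar–Flynn–Oyamada reaction; the 2'-phenoxide adds to the β-carbon while the developing enolate is hydroxylated by peroxide, giving 25, which alkaline peroxide dehydrogenates to the flavonol. Low temperature is used to favour six-membered closure.

Step 16
Reactants: 26 the pentabenzyl bis-flavonol from step 15
Product: 27 2-{4-[4-(3,5-dihydroxy-7-methoxy-4-oxo-4H-chromen-2-yl)-2-hydroxyphenoxy]-3-methoxyphenyl}-3,5,7-trihydroxy-4H-chromen-4-one (target)
Conditions: H2 (1 atm), 10% Pd/C, THF/MeOH, rt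
Reagents that add atoms: none
Why: Hydrogenolysis of five benzyl ethers; methyl ethers, the diaryl ether and the tetrasubstituted C2=C3 bonds of both flavonols are not expected to react under these mild conditions.

## Compound list

1 | 4-fluoro-3-hydroxybenzaldehyde | O=Cc1ccc(F)c(O)c1 | starting material
2 | 3-(benzyloxy)-4-fluorobenzaldehyde | O=Cc1ccc(F)c(OCc2ccccc2)c1 | intermediate
3 | 4-bromo-2-methoxyphenol | COc1cc(Br)ccc1O | starting material
4 | 3-(benzyloxy)-4-(4-bromo-2-methoxyphenoxy)benzaldehyde | O=Cc1ccc(Oc2ccc(Br)cc2OC)c(OCc2ccccc2)c1 | intermediate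
5 | 2-[3-(benzyloxy)-4-(4-bromo-2-methoxyphenoxy)phenyl]-1,3-dioxolane | Brc1ccc(Oc2ccc(C3OCCO3)cc2OCc2ccccc2)c(OC)c1 | intermediate
6 | (benzyloxy)acetyl chloride | O=C(Cl)COCc1ccccc1 | starting material
7 | N,O-dimethylhydroxylamine hydrochloride | CNOC.Cl | starting material
8 | 2-(benzyloxy)-N-methoxy-N-methylacetamide | CON(C)C(=O)COCc1ccccc1 | intermediate
9 | {4-[2-(benzyloxy)-4-(1,3-dioxolan-2-yl)phenoxy]-3-methoxyphenyl}lithium | [Li]c1ccc(Oc2ccc(C3OCCO3)cc2OCc2ccccc2)c(OC)c1 | intermediate
10 | lithium 2-(benzyloxy)-1-{4-[2-(benzyloxy)-4-(1,3-dioxolan-2-yl)phenoxy]-3-methoxyphenyl}-1-[methoxy(methyl)amino]ethan-1-olate (racemic) | [Li]OC(COCc1ccccc1)(N(C)OC)c1ccc(Oc2ccc(C3OCCO3)cc2OCc2ccccc2)c(OC)c1 | intermediate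
11 | 2-(benzyloxy)-1-{4-[2-(benzyloxy)-4-(1,3-dioxolan-2-yl)phenoxy]-3-methoxyphenyl}ethan-1-one | O=C(COCc1ccccc1)c1ccc(Oc2ccc(C3OCCO3)cc2OCc2ccccc2)c(OC)c1 | intermediate
12 | 5-bromoresorcinol | Oc1cc(O)cc(Br)c1 | starting material
13 | 1,3-bis(benzyloxy)-5-bromobenzene | Brc1cc(OCc2ccccc2)cc(OCc2ccccc2)c1 | intermediate
14 | N-{[2,4-bis(benzyloxy)-6-bromophenyl]methylidene}-N-methylmethanaminium chloride | C[N+](C)=Cc1c(Br)cc(OCc2ccccc2)cc1OCc1ccccc1.[Cl-] | intermediate
15 | 2,4-bis(benzyloxy)-6-bromobenzaldehyde | O=Cc1c(Br)cc(OCc2ccccc2)cc1OCc1ccccc1 | intermediate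
16 | lithium (Z)-enolate of 11 | [Li]O/C(=C\OCc1ccccc1)c1ccc(Oc2ccc(C3OCCO3)cc2OCc2ccccc2)c(OC)c1 | intermediate
17 | 2-(benzyloxy)-3-[2,4-bis(benzyloxy)-6-bromophenyl]-1-{4-[2-(benzyloxy)-4-(1,3-dioxolan-2-yl)phenoxy]-3-methoxyphenyl}-3-hydroxypropan-1-one (racemic diastereomers) | OC(c1c(Br)cc(OCc2ccccc2)cc1OCc1ccccc1)C(OCc1ccccc1)C(=O)c1ccc(Oc2ccc(C3OCCO3)cc2OCc2ccccc2)c(OC)c1 | intermediate
18 | 2-(benzyloxy)-1-[2,4-bis(benzyloxy)-6-bromophenyl]-3-{4-[2-(benzyloxy)-4-(1,3-dioxolan-2-yl)phenoxy]-3-methoxyphenyl}propane-1,3-dione (racemic) | O=C(c1c(Br)cc(OCc2ccccc2)cc1OCc1ccccc1)C(OCc1ccccc1)C(=O)c1ccc(Oc2ccc(C3OCCO3)cc2OCc2ccccc2)c(OC)c1 | intermediate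
19 | 3,5,7-tris(benzyloxy)-2-{4-[2-(benzyloxy)-4-(1,3-dioxolan-2-yl)phenoxy]-3-methoxyphenyl}-4H-chromen-4-one | O=c1c(OCc2ccccc2)c(-c2ccc(Oc3ccc(C4OCCO4)cc3OCc3ccccc3)c(OC)c2)oc2cc(OCc3ccccc3)cc(OCc3ccccc3)c12 | intermediate
20 | 3-(benzyloxy)-4-{2-methoxy-4-[3,5,7-tris(benzyloxy)-4-oxo-4H-chromen-2-yl]phenoxy}benzaldehyde | O=Cc1ccc(Oc2ccc(cc2OC)-c2oc3cc(OCc4ccccc4)cc(OCc4ccccc4)c3c(=O)c2OCc2ccccc2)c(OCc2ccccc2)c1 | intermediate
21 | 1-(2,4,6-trihydroxyphenyl)ethan-1-one | CC(=O)c1c(O)cc(O)cc1O | starting material
22 | 1-(2,6-dihydroxy-4-methoxyphenyl)ethan-1-one | CC(=O)c1c(O)cc(OC)cc1O | intermediate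
23 | 1-[2-(benzyloxy)-6-hydroxy-4-methoxyphenyl]ethan-1-one | CC(=O)c1c(O)cc(OC)cc1OCc1ccccc1 | intermediate
24 | (E)-1-[2-(benzyloxy)-6-hydroxy-4-methoxyphenyl]-3-[3-(benzyloxy)-4-{2-methoxy-4-[3,5,7-tris(benzyloxy)-4-oxo-4H-chromen-2-yl]phenoxy}phenyl]prop-2-en-1-one | COc1cc(O)c(C(=O)/C=C/c2ccc(Oc3ccc(cc3OC)-c3oc4cc(OCc5ccccc5)cc(OCc5ccccc5)c4c(=O)c3OCc3ccccc3)c(OCc3ccccc3)c2)c(OCc2ccccc2)c1 | intermediate
25 | trans-5-(benzyloxy)-2-[3-(benzyloxy)-4-{2-methoxy-4-[3,5,7-tris(benzyloxy)-4-oxo-4H-chromen-2-yl]phenoxy}phenyl]-3-hydroxy-7-methoxychroman-4-one (racemic) | c1(ccc(Oc2ccc(cc2OC)-c2oc3cc(OCc4ccccc4)cc(OCc4ccccc4)c3c(=O)c2OCc2ccccc2)c(OCc2ccccc2)c1)[C@@H]1[C@H](C(=O)c2c(cc(cc2O1)OC)OCc2ccccc2)O | intermediate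
26 | 5-(benzyloxy)-2-[3-(benzyloxy)-4-{2-methoxy-4-[3,5,7-tris(benzyloxy)-4-oxo-4H-chromen-2-yl]phenoxy}phenyl]-3-hydroxy-7-methoxy-4H-chromen-4-one | COc1cc(OCc2ccccc2)c2c(=O)c(O)c(-c3ccc(Oc4ccc(cc4OC)-c4oc5cc(OCc6ccccc6)cc(OCc6ccccc6)c5c(=O)c4OCc4ccccc4)c(OCc4ccccc4)c3)oc2c1 | intermediate
27 | 2-{4-[4-(3,5-dihydroxy-7-methoxy-4-oxo-4H-chromen-2-yl)-2-hydroxyphenoxy]-3-methoxyphenyl}-3,5,7-trihydroxy-4H-chromen-4-one | COc1cc(O)c2c(=O)c(O)c(-c3ccc(Oc4ccc(-c5oc6cc(O)cc(O)c6c(=O)c5O)cc4OC)c(O)c3)oc2c1 | target

## Step count and least certain steps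

Total: 16 steps. Longest linear sequence: 11 steps (steps 1, 2, 3, 5, 8, 9, 10, 11, 14, 15, 16, from 1 to 27).

**Step 10 (key step).** The bromide sits between the twisted ketone and a ring hydrogen on an electron-rich ring, so oxidative addition may be slow. Reduction of the C–Br bond or retro-Claisen fragmentation of the hindered diketone by carbonate and traces of water could then take over.
Fallback, from 11 back to the route at 20, with ring A returned to the nucleophilic role: 2,4,6-trihydroxybenzaldehyde would be benzylated at its two more reactive hydroxyls to 2,4-bis(benzyloxy)-6-hydroxybenzaldehyde F1, and the chelated hydroxyl capped with chloromethyl methyl ether to give 2,4-bis(benzyloxy)-6-(methoxymethoxy)benzaldehyde F2. Addition of the enolate 16 to F2 should give the aldol adduct F3, and Dess–Martin oxidation the 1-(2-methoxymethoxyaryl)-1,3-diketone F4. Aqueous HCl in THF/MeOH would then remove the methoxymethyl group, close ring C by the classical cyclodehydration of an ortho-hydroxyaryl diketone and hydrolyse the dioxolane, giving 20 directly.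

**Step 15.** Closure may be diverted to the five-membered ring: the 6'-benzyloxy group twists the enone out of the plane of ring A, which favours attack of the phenoxide at the α-carbon and formation of a benzylidene benzofuranone in place of the flavonol.
Fallback, from 20 and 23 back to the route at 26, separating epoxidation from cyclisation: 23 would be converted into 1-[2-(benzyloxy)-4-methoxy-6-(methoxymethoxy)phenyl]ethan-1-one F5 and condensed with 20 to the 2'-protected chalcone F6. Weitz–Scheffer epoxidation with alkaline hydrogen peroxide should give the trans epoxide F7. Aqueous HCl in MeOH/THF would release the phenol, which opens the epoxide at the benzylic carbon in the 6-endo mode to give 25, now isolated. Dehydrogenation of 25 with I2 and KOAc in AcOH would give 26.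

**Step 8.** The aldehyde 15 is flanked by bromine and a benzyloxy group and is electron-rich, so addition may be incomplete and the aldolate may revert on warming.
Fallback, from 15 and 11 back to the route at 18, replacing aldol and oxidation by C-acylation: Pinnick oxidation of 15 would give 2,4-bis(benzyloxy)-6-bromobenzoic acid F8, which via its acid chloride and 1H-benzotriazole gives the N-acylbenzotriazole F9. Two equivalents of the enolate 16 and F9 should then give 18 by C-acylation.

**Step 2.** The benzyloxy group ortho to fluorine donates into the carbon under attack, so the substitution may be sluggish, and prolonged heating in basic DMSO could degrade the aldehyde.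
Fallback, from 3 back to the route at 4, by copper catalysis: commercial 3-hydroxy-4-iodobenzaldehyde would be benzylated to 3-(benzyloxy)-4-iodobenzaldehyde F10 and coupled with 3 in an Ullmann ether synthesis (CuI, picolinic acid, Cs2CO3, DMSO, 90 °C). The activated iodide should react well before the electron-rich bromide of 3.

**Step 5.** Proton transfer from the α-methylene of 8 to the aryllithium 9 may compete with addition and return the debrominated arene.
Fallback, from 5 back to the route at 11, in two steps: the aryllithium 9 would be added to commercial (benzyloxy)acetaldehyde, which should react faster than it enolises at −78 °C, to give the benzylic alcohol 2-(benzyloxy)-1-{4-[2-(benzyloxy)-4-(1,3-dioxolan-2-yl)phenoxy]-3-methoxyphenyl}ethan-1-ol F11. Oxidation of F11 with MnO2 in CH2Cl2 would give 11.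

## Further compounds

F1 | step 10 | 2,4-bis(benzyloxy)-6-hydroxybenzaldehyde | O=Cc1c(O)cc(OCc2ccccc2)cc1OCc1ccccc1
F2 | step 10 | 2,4-bis(benzyloxy)-6-(methoxymethoxy)benzaldehyde | O=Cc1c(OCOC)cc(OCc2ccccc2)cc1OCc1ccccc1
F3 | step 10 | 2-(benzyloxy)-3-[2,4-bis(benzyloxy)-6-(methoxymethoxy)phenyl]-1-{4-[2-(benzyloxy)-4-(1,3-dioxolan-2-yl)phenoxy]-3-methoxyphenyl}-3-hydroxypropan-1-one (racemic diastereomers) | OC(c1c(OCOC)cc(OCc2ccccc2)cc1OCc1ccccc1)C(OCc1ccccc1)C(=O)c1ccc(Oc2ccc(C3OCCO3)cc2OCc2ccccc2)c(OC)c1
F4 | step 10 | 2-(benzyloxy)-1-[2,4-bis(benzyloxy)-6-(methoxymethoxy)phenyl]-3-{4-[2-(benzyloxy)-4-(1,3-dioxolan-2-yl)phenoxy]-3-methoxyphenyl}propane-1,3-dione (racemic) | O=C(c1c(OCOC)cc(OCc2ccccc2)cc1OCc1ccccc1)C(OCc1ccccc1)C(=O)c1ccc(Oc2ccc(C3OCCO3)cc2OCc2ccccc2)c(OC)c1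
F5 | step 15 | 1-[2-(benzyloxy)-4-methoxy-6-(methoxymethoxy)phenyl]ethan-1-one | CC(=O)c1c(OCOC)cc(OC)cc1OCc1ccccc1
F6 | step 15 | (E)-1-[2-(benzyloxy)-4-methoxy-6-(methoxymethoxy)phenyl]-3-[3-(benzyloxy)-4-{2-methoxy-4-[3,5,7-tris(benzyloxy)-4-oxo-4H-chromen-2-yl]phenoxy}phenyl]prop-2-en-1-one | COCOc1cc(OC)cc(OCc2ccccc2)c1C(=O)/C=C/c1ccc(Oc2ccc(cc2OC)-c2oc3cc(OCc4ccccc4)cc(OCc4ccccc4)c3c(=O)c2OCc2ccccc2)c(OCc2ccccc2)c1
F7 | step 15 | trans-epoxide of F6 (racemic) | COCOc1cc(OC)cc(OCc2ccccc2)c1C(=O)[C@H]1O[C@@H]1c1ccc(Oc2ccc(cc2OC)-c2oc3cc(OCc4ccccc4)cc(OCc4ccccc4)c3c(=O)c2OCc2ccccc2)c(OCc2ccccc2)c1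
F8 | step 8 | 2,4-bis(benzyloxy)-6-bromobenzoic acid | OC(=O)c1c(Br)cc(OCc2ccccc2)cc1OCc1ccccc1
F9 | step 8 | (1H-benzotriazol-1-yl)[2,4-bis(benzyloxy)-6-bromophenyl]methanone | O=C(c1c(Br)cc(OCc2ccccc2)cc1OCc1ccccc1)n1nnc2ccccc21
F10 | step 2 | 3-(benzyloxy)-4-iodobenzaldehyde | O=Cc1ccc(I)c(OCc2ccccc2)c1
F11 | step 5 | 2-(benzyloxy)-1-{4-[2-(benzyloxy)-4-(1,3-dioxolan-2-yl)phenoxy]-3-methoxyphenyl}ethan-1-ol (racemic) | OC(COCc1ccccc1)c1ccc(Oc2ccc(C3OCCO3)cc2OCc2ccccc2)c(OC)c1
A1 | alternative 1 | methyl 4-[2-(benzyloxy)-4-(1,3-dioxolan-2-yl)phenoxy]-3-methoxybenzoate | COC(=O)c1ccc(Oc2ccc(C3OCCO3)cc2OCc2ccccc2)c(OC)c1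
A2 | alternative 1 | methyl 3-methoxy-2-oxo-2H-pyran-5-carboxylate | COC(=O)C1=COC(=O)C(OC)=C1
A3 | alternative 1 | 2-[3-(benzyloxy)-4-(ethynyloxy)phenyl]-1,3-dioxolane | C#COc1ccc(C2OCCO2)cc1OCc1ccccc1
A4 | alternative 2 | methyl (E)-9-{4-[2-(benzyloxy)-4-(1,3-dioxolan-2-yl)phenoxy]-3-methoxyphenyl}-3,5,7-trioxonon-8-enoate | COC(=O)CC(=O)CC(=O)CC(=O)/C=C/c1ccc(Oc2ccc(C3OCCO3)cc2OCc2ccccc2)c(OC)c1
A5 | alternative 2 | Mg(OMe)2 (magnesium dimethoxide) | CO[Mg]OC
A6 | alternative 2 | (E)-3-{4-[2-(benzyloxy)-4-(1,3-dioxolan-2-yl)phenoxy]-3-methoxyphenyl}-1-(2,4,6-trihydroxyphenyl)prop-2-en-1-one | O=C(/C=C/c1ccc(Oc2ccc(C3OCCO3)cc2OCc2ccccc2)c(OC)c1)c1c(O)cc(O)cc1O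
A7 | alternative 3 | methyl 4-[2-(benzyloxy)-4-(3-(benzyloxy)-5-bromo-4-oxo-4H-pyran-2-yl)phenoxy]-3-methoxybenzoate | COC(=O)c1ccc(Oc2ccc(-c3occ(Br)c(=O)c3OCc3ccccc3)cc2OCc2ccccc2)c(OC)c1
A8 | alternative 3 | 1,3-dimethoxy-1-(trimethylsilyloxy)buta-1,3-diene | C=C(OC)C=C(OC)O[Si](C)(C)C
A9 | alternative 3 | methyl 4-[2-(benzyloxy)-4-(3-(benzyloxy)-5-hydroxy-7-methoxy-4-oxo-4H-chromen-2-yl)phenoxy]-3-methoxybenzoate | COC(=O)c1ccc(Oc2ccc(-c3oc4cc(OC)cc(O)c4c(=O)c3OCc3ccccc3)cc2OCc2ccccc2)c(OC)c1
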